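**Plan**
Cuts, in retrosynthetic order: the three phenol O–SEM bonds; C3=C4 of the pyran ring (olefin metathesis); the Cα=Cβ bond of a chalcone that stands for the C5–CH2CH2–CO chain (aldol condensation, then 1,4-reduction); C5–CHO; C4=CH2; and C8a–O1. This leaves fluoroaldehyde 1, (R)-linalool 5 and 2,4-dihydroxyacetophenone 16.
Enabling feature: C2 carries O1, a methyl group, the alkene carbon C3 and the side-chain CH2, which are exactly the four substituents of the carbinol carbon of 5. C4 sits on C4a of ring A, ortho to the O1-bearing C8a, so one vinyl group on each side of the ether is enough to close the pyran.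
Forward: ring A and 5 are joined through O1 (SNAr), and the formyl group becomes the C4 vinyl group. The prenyl end is transposed to the E tertiary allylic alcohol, ring B is attached through C5, and the only ring made, the 2H-pyran, closes next to last.
Stereochemistry: C2 (R) is bought with 5 and none of its four bonds is ever broken. The side-chain E alkene comes from a selenoxide syn elimination.

Key step: step 11

Assumption: commercial (R)-(−)-linalool is taken as the single enantiomer. No step touches a bond at its carbinol carbon, so the enantiomeric purity of 24 should equal that of the purchased 5.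
Abbreviations and numbering: SEM = CH2OCH2CH2SiMe3, and "SEM-oxy" = [2-(trimethylsilyl)ethoxy]methoxy. Chromene atoms are O1, C2, C3, C4, C4a, C5–C8, C8a; ring A is the benzo ring of the chromene and ring B the resorcinol ring. Compounds 7–21 hold a tertiary allyl aryl ether and are kept acid-free and below about 50 °C. Chromenes 22–24 are kept from light.

Step 1
Reactants: 1 6-bromo-2-fluoro-3-methoxybenzaldehyde
Product: 3 6-bromo-2-fluoro-3-hydroxybenzaldehyde, via aryloxydibromoborane 2 (not isolated)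
Conditions: BBr3, CH2Cl2, −78 → 0 °C; then H2O
Reagents that add atoms: none
Why: Lewis-acid cleavage of an aryl methyl ether (BBr3 binds the methoxy oxygen, bromide removes CH3 by SN2) spares CHO, C–F and C–Br at low temperature, and it is done now because no later intermediate would survive a demethylation.

Step 2
Reactants: 3 6-bromo-2-fluoro-3-hydroxybenzaldehyde
Product: 4 6-bromo-2-fluoro-3-(SEM-oxy)benzaldehyde
Conditions: SEMCl, i-Pr2NEt, CH2Cl2, 0 °C → rt
Reagents that add atoms: 2-(trimethylsilyl)ethoxymethyl chloride (SEMCl), ClCOCC[Si](C)(C)C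
Why: Williamson-type O-alkylation of an acidic ortho-fluorophenol with an α-chloro ether; the acetal is preferred to an aryl silyl ether because it is slim beside the C–F carbon, resists the fluoride released in step 3 and the KOH of step 9 (where this oxygen lies para to a formyl group), and still falls to fluoride at the end.

Step 3
Reactants: 4 6-bromo-2-fluoro-3-(SEM-oxy)benzaldehyde; 5 (R)-linalool
Product: 7 6-bromo-2-{[(3R)-3,7-dimethylocta-1,6-dien-3-yl]oxy}-3-(SEM-oxy)benzaldehyde, via potassium linaloolate 6 (not isolated)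
Conditions: 5 (slight excess), KN(SiMe3)2, THF, 0 °C; then 4, THF–DMF, 0 °C → rt
Reagents that add atoms: none
Why: Nucleophilic aromatic substitution by addition–elimination at the C–F carbon ortho to the formyl group, which stabilises the Meisenheimer adduct; fluoride leaves far faster than the ortho bromide, and since only the O–H bond of 5 is broken the future C2 is carried over with its R configuration.

Step 4
Reactants: 7 6-bromo-2-{[(3R)-3,7-dimethylocta-1,6-dien-3-yl]oxy}-3-(SEM-oxy)benzaldehyde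
Product: 8 1-bromo-3-{[(3R)-3,7-dimethylocta-1,6-dien-3-yl]oxy}-2-ethenyl-4-(SEM-oxy)benzene
Conditions: MePPh3Br, KOt-Bu, THF, 0 °C → rt
Reagents that add atoms: methyltriphenylphosphonium bromide, C[P+](c1ccccc1)(c1ccccc1)c1ccccc1.[Br-]
Why: Wittig methylenation of a non-enolisable benzaldehyde installs C4=CH2 under basic conditions at or below room temperature, which harm neither the aryl bromide nor the heat- and acid-sensitive tertiary ether.

Step 5
Reactants: 8 1-bromo-3-{[(3R)-3,7-dimethylocta-1,6-dien-3-yl]oxy}-2-ethenyl-4-(SEM-oxy)benzene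
Product: 9 1-bromo-3-{[(3R)-5-(3,3-dimethyloxiran-2-yl)-3-methylpent-1-en-3-yl]oxy}-2-ethenyl-4-(SEM-oxy)benzene (both epimers at the oxirane CH)
Conditions: mCPBA (1.0 equiv), CH2Cl2 over aq NaHCO3, 0 °C
Reagents that add atoms: 3-chloroperoxybenzoic acid (mCPBA), OOC(=O)c1cccc(Cl)c1
Why: Prilezhaev epoxidation picks the electron-rich trisubstituted alkene over the twisted 2,6-disubstituted styrene and the inductively deactivated vinyl group; the oxirane stereocentre forms without control, but both epimers converge in step 6.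

Step 6
Reactants: 9 1-bromo-3-{[(3R)-5-(3,3-dimethyloxiran-2-yl)-3-methylpent-1-en-3-yl]oxy}-2-ethenyl-4-(SEM-oxy)benzene
Product: 12 (3E,6R)-6-[3-bromo-2-ethenyl-6-(SEM-oxy)phenoxy]-2,6-dimethylocta-3,7-dien-2-ol, via hydroxy selenide 10 (not isolated), via selenoxide 11 (not isolated)
Conditions: PhSeSePh, NaBH4, EtOH, rt; then 9, rt → 45 °C; then THF, 30% H2O2, 0 °C → rt
Reagents that add atoms: none
Why: Epoxide-to-allylic-alcohol transposition by the organoselenium route: PhSe− opens the oxirane by SN2 at its less substituted carbon, and the selenoxide undergoes syn elimination towards the only β-hydrogens (the neighbouring CH2), which should give the E alkene and erase the uncontrolled centre.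

Step 7
Reactants: 12 (3E,6R)-6-[3-bromo-2-ethenyl-6-(SEM-oxy)phenoxy]-2,6-dimethylocta-3,7-dien-2-ol
Product: 15 2-ethenyl-3-{[(3R,5E)-7-hydroxy-3,7-dimethylocta-1,5-dien-3-yl]oxy}-4-(SEM-oxy)benzaldehyde, via dilithio species 13 (not isolated), via lithium hemiaminal alkoxide 14 (not isolated)
Conditions: n-BuLi (2.2 equiv), THF, −78 °C; DMF, −78 → 0 °C; then H2O
Reagents that add atoms: N,N-dimethylformamide (DMF), CN(C)C=O
Why: Bromine–lithium exchange followed by formylation with DMF; the first equivalent of n-BuLi takes the alcohol proton, and the second exchanges at −78 °C faster than it adds to the styrene or lithiates next to the SEM-oxy group, as is known for 2-bromostyrenes.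

Step 8
Reactants: 16 2,4-dihydroxyacetophenone
Product: 18 1-[2,4-bis(SEM-oxy)phenyl]ethan-1-one, via disodium phenolate 17 (not isolated)
Conditions: NaH (2.2 equiv), DMF, 0 °C; then SEMCl, 0 °C → rt
Reagents that add atoms: 2-(trimethylsilyl)ethoxymethyl chloride (SEMCl), ClCOCC[Si](C)(C)C
Why: Double Williamson O-alkylation; NaH also frees the chelated 2-hydroxyl, and capping both phenols keeps acidic protons away from the enolate of step 9, the copper hydride of step 10 and the ruthenium carbene of step 11.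

Step 9
Reactants: 15 2-ethenyl-3-{[(3R,5E)-7-hydroxy-3,7-dimethylocta-1,5-dien-3-yl]oxy}-4-(SEM-oxy)benzaldehyde; 18 1-[2,4-bis(SEM-oxy)phenyl]ethan-1-one
Product: 20 (2E)-1-[2,4-bis(SEM-oxy)phenyl]-3-[2-ethenyl-3-{[(3R,5E)-7-hydroxy-3,7-dimethylocta-1,5-dien-3-yl]oxy}-4-(SEM-oxy)phenyl]prop-2-en-1-one, via aldol adduct 19 (not isolated)
Conditions: KOH, EtOH, rt
Reagents that add atoms: none
Why: Claisen–Schmidt condensation (crossed aldol, then E1cB loss of water) between a non-enolisable aldehyde and a methyl ketone should give the E chalcone, and SEM acetals, the three alkenes and the tertiary alcohol are inert to ethanolic KOH.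

Step 10
Reactants: 20 (2E)-1-[2,4-bis(SEM-oxy)phenyl]-3-[2-ethenyl-3-{[(3R,5E)-7-hydroxy-3,7-dimethylocta-1,5-dien-3-yl]oxy}-4-(SEM-oxy)phenyl]prop-2-en-1-one
Product: 21 1-[2,4-bis(SEM-oxy)phenyl]-3-[2-ethenyl-3-{[(3R,5E)-7-hydroxy-3,7-dimethylocta-1,5-dien-3-yl]oxy}-4-(SEM-oxy)phenyl]propan-1-one
Conditions: [(Ph3P)CuH]6, H2O, degassed toluene, rt
Reagents that add atoms: none
Why: Conjugate reduction with the phosphine-stabilised copper hydride [(Ph3P)CuH]6 delivers hydride only to the β-carbon of the enone and water supplies the α-proton, so the styrene, the vinyl group, the side-chain alkene and the ketone should stay untouched.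

Step 11
Reactants: 21 1-[2,4-bis(SEM-oxy)phenyl]-3-[2-ethenyl-3-{[(3R,5E)-7-hydroxy-3,7-dimethylocta-1,5-dien-3-yl]oxy}-4-(SEM-oxy)phenyl]propan-1-one
Product: 22 1-[2,4-bis(SEM-oxy)phenyl]-3-{(2R)-2-[(2E)-4-hydroxy-4-methylpent-2-en-1-yl]-2-methyl-8-(SEM-oxy)-2H-chromen-5-yl}propan-1-one
Conditions: second-generation Grubbs catalyst RuCl2(=CHPh)(PCy3)(H2IMes) (5 mol %), CH2Cl2 (2 mM), 40 °C, Ar sparge, dark
Reagents that add atoms: none
Why: By the Chauvin mechanism the ruthenium benzylidene exchanges with the terminal CH2 of the styrene on C4a, the resulting carbene at C4 adds [2+2] to the vinyl group on C2, and cycloreversion of the ruthenacyclobutane forms C3=C4 while Ru=CH2 carries the chain and ethylene escapes. The closest known reaction type is ring-closing metathesis of 2-vinylphenyl ethers of tertiary vinyl carbinols to 2,2-disubstituted 2H-chromenes. The one ring made, the 2H-pyran (O1, C2, C3, C4, C4a, C8a), closes as a six-membered ring with both reacting carbons inside it, so the new alkene is endocyclic and Z by ring constraint. No stereocentre is created, and C2 is a spectator whose four bonds stay intact, so the R configuration of 5 persists. The step needs chemoselectivity among three alkenes: the two monosubstituted ones engage first, whereas the side-chain E alkene is 1,2-disubstituted, abuts a fully substituted carbinol carbon and could only give a cyclobutene with C3 or a seven-membered benzoxepine with C4, which is why the prenyl end was transposed beforehand, since an intact linalyl chain would close to a cyclopentene with loss of isobutene. High dilution holds back dimerisation through the styrene, and 40 °C in the dark stays below the onset of aromatic Claisen rearrangement of 21 and of electrocyclic opening of 22.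

Step 12
Reactants: 22 1-[2,4-bis(SEM-oxy)phenyl]-3-{(2R)-2-[(2E)-4-hydroxy-4-methylpent-2-en-1-yl]-2-methyl-8-(SEM-oxy)-2H-chromen-5-yl}propan-1-one
Product: 24 1-(2,4-dihydroxyphenyl)-3-{(2R)-8-hydroxy-2-[(2E)-4-hydroxy-4-methylpent-2-en-1-yl]-2-methyl-2H-chromen-5-yl}propan-1-one, via tris(tetrabutylammonium) phenolate 23 (not isolated)
Conditions: n-Bu4NF, THF–DMPU, 4 Å molecular sieves, 45 °C, Ar, dark; then AcOH
Reagents that add atoms: none
Why: Fluoride-induced fragmentation of phenol SEM ethers (attack at silicon, loss of ethylene and formaldehyde, release of the phenolate) runs without acid, so the tertiary allylic alcohol, both alkenes and the C2–O1 bond should survive, and AcOH then protonates the phenolates.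

**Compound list**
1 | 6-bromo-2-fluoro-3-methoxybenzaldehyde | COc1ccc(Br)c(C=O)c1F | starting material
2 | (4-bromo-2-fluoro-3-formylphenoxy)dibromoborane | O=Cc1c(Br)ccc(OB(Br)Br)c1F | intermediate
3 | 6-bromo-2-fluoro-3-hydroxybenzaldehyde | O=Cc1c(Br)ccc(O)c1F | intermediate
4 | 6-bromo-2-fluoro-3-(SEM-oxy)benzaldehyde | O=Cc1c(Br)ccc(OCOCC[Si](C)(C)C)c1F | intermediate
5 | (R)-linalool, (3R)-3,7-dimethylocta-1,6-dien-3-ol | CC(C)=CCC[C@](O)(C)C=C | starting material
6 | potassium (R)-linaloolate | CC(C)=CCC[C@]([O-])(C)C=C.[K+] | intermediate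
7 | 6-bromo-2-{[(3R)-3,7-dimethylocta-1,6-dien-3-yl]oxy}-3-(SEM-oxy)benzaldehyde | CC(C)=CCC[C@](C)(C=C)Oc1c(C=O)c(Br)ccc1OCOCC[Si](C)(C)C | intermediate
8 | 1-bromo-3-{[(3R)-3,7-dimethylocta-1,6-dien-3-yl]oxy}-2-ethenyl-4-(SEM-oxy)benzene | CC(C)=CCC[C@](C)(C=C)Oc1c(C=C)c(Br)ccc1OCOCC[Si](C)(C)C | intermediate
9 | 1-bromo-3-{[(3R)-5-(3,3-dimethyloxiran-2-yl)-3-methylpent-1-en-3-yl]oxy}-2-ethenyl-4-(SEM-oxy)benzene, both oxirane epimers | CC1(C)OC1CC[C@](C)(C=C)Oc1c(C=C)c(Br)ccc1OCOCC[Si](C)(C)C | intermediate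
10 | (6R)-6-[3-bromo-2-ethenyl-6-(SEM-oxy)phenoxy]-2,6-dimethyl-3-(phenylselanyl)oct-7-en-2-ol, both C3 epimers | CC(C)(O)C([Se]c1ccccc1)CC[C@](C)(C=C)Oc1c(C=C)c(Br)ccc1OCOCC[Si](C)(C)C | intermediate
11 | selenoxide of 10 | CC(C)(O)C([Se](=O)c1ccccc1)CC[C@](C)(C=C)Oc1c(C=C)c(Br)ccc1OCOCC[Si](C)(C)C | intermediate
12 | (3E,6R)-6-[3-bromo-2-ethenyl-6-(SEM-oxy)phenoxy]-2,6-dimethylocta-3,7-dien-2-ol | CC(C)(O)/C=C/C[C@](C)(C=C)Oc1c(C=C)c(Br)ccc1OCOCC[Si](C)(C)C | intermediate
13 | aryllithium and lithium alkoxide derived from 12 | CC(C)(O[Li])/C=C/C[C@](C)(C=C)Oc1c(C=C)c([Li])ccc1OCOCC[Si](C)(C)C | intermediate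
14 | DMF adduct of 13, dilithium hemiaminal alkoxide | CC(C)(O[Li])/C=C/C[C@](C)(C=C)Oc1c(C=C)c(C(O[Li])N(C)C)ccc1OCOCC[Si](C)(C)C | intermediate
15 | 2-ethenyl-3-{[(3R,5E)-7-hydroxy-3,7-dimethylocta-1,5-dien-3-yl]oxy}-4-(SEM-oxy)benzaldehyde | CC(C)(O)/C=C/C[C@](C)(C=C)Oc1c(C=C)c(C=O)ccc1OCOCC[Si](C)(C)C | intermediate
16 | 2,4-dihydroxyacetophenone | CC(=O)c1ccc(O)cc1O | starting material
17 | disodium 4-acetylbenzene-1,3-diolate | CC(=O)c1ccc([O-])cc1[O-].[Na+].[Na+] | intermediate
18 | 1-[2,4-bis(SEM-oxy)phenyl]ethan-1-one | CC(=O)c1ccc(OCOCC[Si](C)(C)C)cc1OCOCC[Si](C)(C)C | intermediate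
19 | β-hydroxy ketone from 15 and 18, both carbinol epimers | CC(C)(O)/C=C/C[C@](C)(C=C)Oc1c(C=C)c(C(O)CC(=O)c2ccc(OCOCC[Si](C)(C)C)cc2OCOCC[Si](C)(C)C)ccc1OCOCC[Si](C)(C)C | intermediate
20 | (2E)-1-[2,4-bis(SEM-oxy)phenyl]-3-[2-ethenyl-3-{[(3R,5E)-7-hydroxy-3,7-dimethylocta-1,5-dien-3-yl]oxy}-4-(SEM-oxy)phenyl]prop-2-en-1-one | CC(C)(O)/C=C/C[C@](C)(C=C)Oc1c(C=C)c(/C=C/C(=O)c2ccc(OCOCC[Si](C)(C)C)cc2OCOCC[Si](C)(C)C)ccc1OCOCC[Si](C)(C)C | intermediate
21 | 1-[2,4-bis(SEM-oxy)phenyl]-3-[2-ethenyl-3-{[(3R,5E)-7-hydroxy-3,7-dimethylocta-1,5-dien-3-yl]oxy}-4-(SEM-oxy)phenyl]propan-1-one | CC(C)(O)/C=C/C[C@](C)(C=C)Oc1c(C=C)c(CCC(=O)c2ccc(OCOCC[Si](C)(C)C)cc2OCOCC[Si](C)(C)C)ccc1OCOCC[Si](C)(C)C | intermediate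
22 | 1-[2,4-bis(SEM-oxy)phenyl]-3-{(2R)-2-[(2E)-4-hydroxy-4-methylpent-2-en-1-yl]-2-methyl-8-(SEM-oxy)-2H-chromen-5-yl}propan-1-one | CC(C)(O)/C=C/C[C@]1(C)C=Cc2c(CCC(=O)c3ccc(OCOCC[Si](C)(C)C)cc3OCOCC[Si](C)(C)C)ccc(OCOCC[Si](C)(C)C)c2O1 | intermediate
23 | tris(tetrabutylammonium) triphenolate of 24 | CC(C)(O)/C=C/C[C@]1(C)C=Cc2c(CCC(=O)c3ccc([O-])cc3[O-])ccc([O-])c2O1.CCCC[N+](CCCC)(CCCC)CCCC.CCCC[N+](CCCC)(CCCC)CCCC.CCCC[N+](CCCC)(CCCC)CCCC | intermediate
24 | 1-(2,4-dihydroxyphenyl)-3-{(2R)-8-hydroxy-2-[(2E)-4-hydroxy-4-methylpent-2-en-1-yl]-2-methyl-2H-chromen-5-yl}propan-1-one (CNP0311864.1) | CC(C)(O)/C=C/C[C@]1(C)C=Cc2c(CCC(=O)c3ccc(O)cc3O)ccc(O)c2O1 | target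

**Step count and risks**
Total step count: 12. Longest linear sequence: 11 steps (1 to 24 through steps 1–7 and 9–12). Step 8 is a one-step side branch.

Step 3. The displacement may stall, because the reacting carbon lies between the formyl and SEM-oxy groups. The tertiary alkoxide may instead add to the formyl group and start hydride transfer between aldehyde molecules. The fallback uses another activating group. Setting out from 4, I2 and aqueous NH3 in THF turn the formyl group into a nitrile, the fluoro nitrile F1. Alkoxide 6 then displaces fluoride from this more strongly activated ring, which offers the alkoxide no carbonyl to attack, to give the linalyl ether nitrile F2. i-Bu2AlH in toluene at −78 °C adds once to give the N-aluminio aldimine F3, and buffered aqueous hydrolysis comes back to the route at 7.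

Step 11. The ruthenium carbene may be diverted to the side-chain alkene, helped by the free allylic hydroxyl. That would mean seven-membered closure or loss of the chain end. Slow engagement of the crowded vinyl group also leaves time for dimerisation through the styrene. The fallback closes the ring before the third alkene exists.
- Setting out from epoxide 9, which holds only the two terminal alkenes, RuCl2(=CHPh)(PCy3)(H2IMes) in dilute CH2Cl2 closes the pyran to the bromochromene epoxide F4.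
- PhSeNa in EtOH opens it to the chromene hydroxy selenide F5, H2O2 oxidises this to the chromene selenoxide F6, and syn elimination gives the bromochromene allylic alcohol F7.
- n-BuLi (2.2 equiv, THF, −78 °C) gives the chromene dilithio species F8, DMF the chromene hemiaminal alkoxide F9, and water the chromene-5-carbaldehyde F10.
- KOH in EtOH condenses this aldehyde with 18 through the chromene aldol adduct F11 to the chromenyl chalcone F12.
- [(Ph3P)CuH]6 reduces the enone of that chalcone, coming back to the route at 22.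

Step 12. Cleavage of the electron-rich ring A acetal may lag behind the two on ring B. Longer heating with fluoride invites three problems: hydroxymethylation of the freed phenolates by formaldehyde, air oxidation of the ring A phenolate, and erosion of C2 through reversible electrocyclic ring opening. The fallback is a protecting-group relay at the chalcone stage. It sets out from 20, where all three SEM-bearing oxygens are conjugated with the enone or the ketone and are therefore better leaving groups.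
- n-Bu4NF in THF at room temperature gives the chalcone triphenolate salt F13, and AcOH frees the trihydroxychalcone F14.
- t-BuMe2SiCl and imidazole in DMF give the tris(silyl) chalcone F15, with the tertiary alcohol staying free.
- [(Ph3P)CuH]6 gives the tris(silyl) dihydrochalcone F16.
- Ring-closing metathesis as in step 11 gives the tris(silyl) chromene F17.
- Et3N·3HF in THF at 0 °C removes the three phenol silyl ethers, coming back to the route at 24.

**Further compounds**
F1 | step 3 | fluoro nitrile, 6-bromo-2-fluoro-3-(SEM-oxy)benzonitrile | N#Cc1c(Br)ccc(OCOCC[Si](C)(C)C)c1F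
F2 | step 3 | linalyl ether nitrile, 6-bromo-2-{[(3R)-3,7-dimethylocta-1,6-dien-3-yl]oxy}-3-(SEM-oxy)benzonitrile | CC(C)=CCC[C@](C)(C=C)Oc1c(C#N)c(Br)ccc1OCOCC[Si](C)(C)C
F3 | step 3 | N-aluminio aldimine, N-(diisobutylaluminio)imine of 7 | CC(C)=CCC[C@](C)(C=C)Oc1c(C=N[Al](CC(C)C)CC(C)C)c(Br)ccc1OCOCC[Si](C)(C)C
F4 | step 11 | bromochromene epoxide, (2R)-5-bromo-2-[2-(3,3-dimethyloxiran-2-yl)ethyl]-2-methyl-8-(SEM-oxy)-2H-chromene, both oxirane epimers | CC1(C)OC1CC[C@]1(C)C=Cc2c(Br)ccc(OCOCC[Si](C)(C)C)c2O1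
F5 | step 11 | chromene hydroxy selenide, 5-[(2R)-5-bromo-2-methyl-8-(SEM-oxy)-2H-chromen-2-yl]-2-methyl-3-(phenylselanyl)pentan-2-ol | CC(C)(O)C([Se]c1ccccc1)CC[C@]1(C)C=Cc2c(Br)ccc(OCOCC[Si](C)(C)C)c2O1
F6 | step 11 | chromene selenoxide, selenoxide of F5 | CC(C)(O)C([Se](=O)c1ccccc1)CC[C@]1(C)C=Cc2c(Br)ccc(OCOCC[Si](C)(C)C)c2O1
F7 | step 11 | bromochromene allylic alcohol, (3E)-5-[(2R)-5-bromo-2-methyl-8-(SEM-oxy)-2H-chromen-2-yl]-2-methylpent-3-en-2-ol | CC(C)(O)/C=C/C[C@]1(C)C=Cc2c(Br)ccc(OCOCC[Si](C)(C)C)c2O1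
F8 | step 11 | chromene dilithio species, aryllithium and lithium alkoxide from F7 | CC(C)(O[Li])/C=C/C[C@]1(C)C=Cc2c([Li])ccc(OCOCC[Si](C)(C)C)c2O1
F9 | step 11 | chromene hemiaminal alkoxide, DMF adduct of F8 | CC(C)(O[Li])/C=C/C[C@]1(C)C=Cc2c(C(O[Li])N(C)C)ccc(OCOCC[Si](C)(C)C)c2O1
F10 | step 11 | chromene-5-carbaldehyde, (2R)-2-[(2E)-4-hydroxy-4-methylpent-2-en-1-yl]-2-methyl-8-(SEM-oxy)-2H-chromene-5-carbaldehyde | CC(C)(O)/C=C/C[C@]1(C)C=Cc2c(C=O)ccc(OCOCC[Si](C)(C)C)c2O1
F11 | step 11 | chromene aldol adduct, β-hydroxy ketone from F10 and 18 | CC(C)(O)/C=C/C[C@]1(C)C=Cc2c(C(O)CC(=O)c3ccc(OCOCC[Si](C)(C)C)cc3OCOCC[Si](C)(C)C)ccc(OCOCC[Si](C)(C)C)c2O1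
F12 | step 11 | chromenyl chalcone, (2E)-1-[2,4-bis(SEM-oxy)phenyl]-3-{(2R)-2-[(2E)-4-hydroxy-4-methylpent-2-en-1-yl]-2-methyl-8-(SEM-oxy)-2H-chromen-5-yl}prop-2-en-1-one | CC(C)(O)/C=C/C[C@]1(C)C=Cc2c(/C=C/C(=O)c3ccc(OCOCC[Si](C)(C)C)cc3OCOCC[Si](C)(C)C)ccc(OCOCC[Si](C)(C)C)c2O1
F13 | step 12 | chalcone triphenolate salt, tris(tetrabutylammonium) salt of F14 | CC(C)(O)/C=C/C[C@](C)(C=C)Oc1c(C=C)c(/C=C/C(=O)c2ccc([O-])cc2[O-])ccc1[O-].CCCC[N+](CCCC)(CCCC)CCCC.CCCC[N+](CCCC)(CCCC)CCCC.CCCC[N+](CCCC)(CCCC)CCCC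
F14 | step 12 | trihydroxychalcone, (2E)-1-(2,4-dihydroxyphenyl)-3-[2-ethenyl-4-hydroxy-3-{[(3R,5E)-7-hydroxy-3,7-dimethylocta-1,5-dien-3-yl]oxy}phenyl]prop-2-en-1-one | CC(C)(O)/C=C/C[C@](C)(C=C)Oc1c(C=C)c(/C=C/C(=O)c2ccc(O)cc2O)ccc1O
F15 | step 12 | tris(silyl) chalcone, tris(tert-butyldimethylsilyl) ether of F14 at the three phenols | CC(C)(O)/C=C/C[C@](C)(C=C)Oc1c(C=C)c(/C=C/C(=O)c2ccc(O[Si](C)(C)C(C)(C)C)cc2O[Si](C)(C)C(C)(C)C)ccc1O[Si](C)(C)C(C)(C)C
F16 | step 12 | tris(silyl) dihydrochalcone, 2,3-dihydro derivative of F15 | CC(C)(O)/C=C/C[C@](C)(C=C)Oc1c(C=C)c(CCC(=O)c2ccc(O[Si](C)(C)C(C)(C)C)cc2O[Si](C)(C)C(C)(C)C)ccc1O[Si](C)(C)C(C)(C)C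
F17 | step 12 | tris(silyl) chromene, tris(tert-butyldimethylsilyl) ether of 24 at the three phenols | CC(C)(O)/C=C/C[C@]1(C)C=Cc2c(CCC(=O)c3ccc(O[Si](C)(C)C(C)(C)C)cc3O[Si](C)(C)C(C)(C)C)ccc(O[Si](C)(C)C(C)(C)C)c2O1
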